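The synthesis rests on disconnecting the bond between the ring alkene carbon C2 and the allylic carbinol carbon C3 of the cyclohexene. In the open-chain precursor both carbons are electrophiles. C3 is an aldehyde. C2 is the sulfur-bearing β-carbon of an unsaturated thioester whose carbonyl is the future CH2O carbon C7. SmI2 reverses the polarity of C3 (ketyl), which attacks C2, and loss of the phenylthio group restores C1=C2. The ring, the ring alkene and the C3 stereocentre thus arise in one operation, whatever the alkene geometry of the precursor. The step exploits the allylic alcohol unit C1=C2–C3(OH) and the C4–C6 triol array, which comes unchanged from L-arabinose.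

Key step: step 6

Remark on locants: C1 is the ring carbon bearing the CH2OBz group (that carbon is C7) and C2 is the ring =CH. C3 (OH), C4 (OH), C5 (OBz) and C6 (OH) follow around the ring, and On is the oxygen on Cn. The same locants are used for the open-chain precursors.

Step 1
Reactants: 1 L-arabinose
Product: 2 3,4-O-isopropylidene-L-arabinopyranose (anomeric mixture; acetonide on the future O5/O4)
Conditions: Me2C(OMe)2, p-TsOH·H2O (cat.), DMF, rt
Reagents that add atoms: 2,2-dimethoxypropane COC(C)(C)OC
Why: Acid-catalysed acetonide formation (transacetalisation) should pick the cis-vicinal diol of the pyranose ring (future O5 and O4) and leave the lactol and all stereocentres untouched.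

Step 2
Reactants: 2 3,4-O-isopropylidene-L-arabinopyranose
Product: 3 1,2-dideoxy-4,5-O-isopropylidene-L-arabino-hex-1-ynitol, HC2≡C1–C6H(OH)–C5H/C4H(acetonide)–C3H2OH
Conditions: MeC(O)C(N2)P(O)(OMe)2, K2CO3, MeOH, rt to 45 °C
Reagents that add atoms: dimethyl (1-diazo-2-oxopropyl)phosphonate CC(=O)C(=[N+]=[N-])P(=O)(OC)OC
Why: The Ohira–Bestmann variant of the Seyferth–Gilbert homologation acts on the open hydroxy-aldehyde tautomer of the lactol and turns its aldehyde carbon (C1) into a terminal alkyne whose new carbon is C2, with C6, C5 and C4 retained from the sugar.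

Step 3
Reactants: 3 1,2-dideoxy-4,5-O-isopropylidene-L-arabino-hex-1-ynitol
Product: 4 bis(triethylsilyl) ether of 3 (silyl ethers on O6 and O3)
Conditions: Et3SiCl, imidazole, CH2Cl2, 0 °C to rt
Reagents that add atoms: chlorotriethylsilane CC[Si](Cl)(CC)CC
Why: Standard silyl ether formation caps both hydroxyls, so that O6 cannot later close a lactol on C3 and the primary ether can be oxidised selectively.

Step 4
Reactants: 4 bis(triethylsilyl) ether of 3
Product: 5 S-phenyl (Z)-3-(phenylsulfanyl)prop-2-enethioate carrying at its α-carbon C1 the L-arabino chain C6(OSiEt3)–C5/C4(acetonide)–C3H2OSiEt3; PhS on C2 is cis to the thioester carbonyl C7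
Conditions: PhSSPh, CO (30 atm), Pd(PPh3)4 (cat.), toluene, 80 °C
Reagents that add atoms: diphenyl disulfide c1ccc(SSc2ccccc2)cc1; carbon monoxide [C-]#[O+]
Why: The palladium-catalysed carbonylative addition of a disulfide to a terminal alkyne (syn thiopalladation with sulfur on the terminal carbon, CO insertion at the internal carbon, C–S reductive elimination) should give the Z adduct regioselectively and install both C7 and the leaving group on C2 in one operation.

Step 5
Reactants: 5 S-phenyl (Z)-3-(phenylsulfanyl)prop-2-enethioate with the silylated L-arabino chain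
Product: 6 the corresponding C3 aldehyde (O6 still silylated)
Conditions: (COCl)2, DMSO, CH2Cl2, −78 to −40 °C; then Et3N, −78 to 0 °C
Reagents that add atoms: none
Why: In this Swern oxidation applied directly to a silyl ether, the chlorosulfonium reagent cleaves the unhindered primary triethylsilyl ether far faster than the secondary one and oxidises it in situ, and the low temperature should preserve the configuration at C4.

Step 6
Reactants: 6 C3 aldehyde bearing the β-(phenylthio) unsaturated thioester
Product: 7 S-phenyl cyclohex-1-ene-1-carbothioate with 3-OH, 4,5-O-isopropylidene and 6-OSiEt3; O3 and O6 on one ring face, O4 and O5 on the other (target configuration)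
Conditions: SmI2 (2.1 equiv, 0.1 M in THF, slow addition), THF (0.01 M), −78 to −20 °C; then aq. NH4Cl
Reagents that add atoms: none
Why: SmI2 transfers one electron to the C3 aldehyde, the nucleophilic samarium ketyl attacks C2 (the sulfur-bearing β-carbon of the unsaturated thioester), the C1 radical so formed expels a phenylthiyl radical by β-scission and thereby restores C1=C2, and the second equivalent of SmI2 reduces that thiyl radical to thiolate. The closest known reaction types are the SmI2 ketyl–olefin cyclisation onto β-heteroatom-substituted acrylates, ketyl–olefin coupling/β-elimination sequences and radical vinylic substitution of vinyl sulfides by addition–fragmentation. The cyclohexene ring closes in the 6-endo-trig mode, secured by the acceptor polarity (C2 is the electrophilic terminus) and by the fully substituted C1, which blocks the 5-exo alternative. C3 is the only new stereocentre: in the chair-like transition state the O6 silyl ether stands axial to avoid allylic strain against the thioester on C1, which makes O5 axial and O4 equatorial, so the bulky samarium-bound O3 takes the equatorial site trans to O4, the axial alternative being syn-diaxial to O5. Because C2 passes through sp3, the Z geometry of 6 (sulfur trans to the chain, useless for a vinyl-metal closure) does not matter and either alkene isomer would converge on 7. The step needs reduction to stop before the γ-oxygenated product or O6 is attacked, which fast C–S scission (no long-lived enolate), two equivalents of SmI2 and the absence of proton source and HMPA should secure.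

Step 7
Reactants: 7 S-phenyl cyclohexenecarbothioate
Product: 8 allylic diol, the C7 hydroxymethyl analogue of 7 (3-OH, 4,5-O-isopropylidene, 6-OSiEt3)
Conditions: i-Bu2AlH, CH2Cl2, −78 to −20 °C; aq. potassium sodium tartrate
Reagents that add atoms: none
Why: The 1,2-hydride reduction of the activated S-aryl thioester by i-Bu2AlH should proceed to the allylic alcohol without touching the alkene, the silyl ether or the acetonide.

Step 8
Reactants: 8 allylic diol
Product: 9 C7 monobenzoate of 8
Conditions: BzCl (1.05 equiv), pyridine, CH2Cl2, −40 to −10 °C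
Reagents that add atoms: benzoyl chloride O=C(Cl)c1ccccc1
Why: In this selective acylation the unhindered primary allylic hydroxyl on C7 should react with one equivalent of benzoyl chloride at low temperature well before the secondary O3–H.

Step 9
Reactants: 9 C7 monobenzoate
Product: 10 [(3R,4S,5R,6S)-3,4,5,6-tetrahydroxycyclohex-1-en-1-yl]methyl benzoate
Conditions: AcOH–H2O (4:1), 45 °C
Reagents that add atoms: none
Why: Mild acid hydrolysis removes the triethylsilyl ether and the acetonide together, while the primary benzoate and all stereocentres are stable under these conditions.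

Step 10
Reactants: 10 [(3R,4S,5R,6S)-3,4,5,6-tetrahydroxycyclohex-1-en-1-yl]methyl benzoate
Product: 12 [(3R,4S,5R,6S)-5-(benzoyloxy)-3,4,6-trihydroxycyclohex-1-en-1-yl]methyl benzoate (target), via cyclic 4,5-orthobenzoate 11 (not isolated)
Conditions: PhC(OMe)3, camphorsulfonic acid (cat.), MeCN, rt; then AcOH–H2O (4:1), 0 °C to rt
Reagents that add atoms: trimethyl orthobenzoate COC(OC)(OC)c1ccccc1; water O
Why: Orthoester exchange picks out the only cis-vicinal diol (O4/O5), and kinetic acid hydrolysis of such a fused 2-methoxy-1,3-dioxolane leaves the ester on the axial oxygen, which is O5 in the favoured half-chair where O6 is pseudoaxial to avoid allylic strain against the C7 side chain.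

Compound list
1 | L-arabinose (pyranose form) | OC1OC[C@H](O)[C@H](O)[C@H]1O | starting material
2 | 3,4-O-isopropylidene-L-arabinopyranose | OC1OC[C@@H]2OC(C)(C)O[C@@H]2[C@H]1O | intermediate
3 | 1,2-dideoxy-4,5-O-isopropylidene-L-arabino-hex-1-ynitol | C#C[C@H](O)[C@H]1OC(C)(C)O[C@H]1CO | intermediate
4 | bis(triethylsilyl) ether of 3 | C#C[C@H](O[Si](CC)(CC)CC)[C@H]1OC(C)(C)O[C@H]1CO[Si](CC)(CC)CC | intermediate
5 | S-phenyl (Z)-3-(phenylsulfanyl)prop-2-enethioate with the silylated L-arabino chain on C1 | O=C(Sc1ccccc1)/C(=C\Sc1ccccc1)[C@H](O[Si](CC)(CC)CC)[C@H]1OC(C)(C)O[C@H]1CO[Si](CC)(CC)CC | intermediate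
6 | C3 aldehyde derived from 5 | O=C(Sc1ccccc1)/C(=C\Sc1ccccc1)[C@H](O[Si](CC)(CC)CC)[C@H]1OC(C)(C)O[C@H]1C=O | intermediate
7 | S-phenyl cyclohex-1-ene-1-carbothioate (3-OH, 4,5-O-isopropylidene, 6-OSiEt3) | O=C(Sc1ccccc1)C1=C[C@@H](O)[C@@H]2OC(C)(C)O[C@@H]2[C@H]1O[Si](CC)(CC)CC | intermediate
8 | allylic diol (C7 hydroxymethyl analogue of 7) | OCC1=C[C@@H](O)[C@@H]2OC(C)(C)O[C@@H]2[C@H]1O[Si](CC)(CC)CC | intermediate
9 | C7 monobenzoate of 8 | O=C(OCC1=C[C@@H](O)[C@@H]2OC(C)(C)O[C@@H]2[C@H]1O[Si](CC)(CC)CC)c1ccccc1 | intermediate
10 | [(3R,4S,5R,6S)-3,4,5,6-tetrahydroxycyclohex-1-en-1-yl]methyl benzoate | O=C(OCC1=C[C@@H](O)[C@H](O)[C@H](O)[C@H]1O)c1ccccc1 | intermediate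
11 | cyclic 4,5-orthobenzoate of 10 (epimers at the orthoester carbon) | O=C(OCC1=C[C@@H](O)[C@@H]2OC(OC)(c3ccccc3)O[C@@H]2[C@H]1O)c1ccccc1 | intermediate
12 | [(3R,4S,5R,6S)-5-(benzoyloxy)-3,4,6-trihydroxycyclohex-1-en-1-yl]methyl benzoate | O=C(OCC1=C[C@@H](O)[C@H](O)[C@H](OC(=O)c2ccccc2)[C@H]1O)c1ccccc1 | target

Total step count: 10. Longest linear sequence: 10.

Steps most likely to fail

Step 6. Several processes could intervene before the 6-endo attack:
- electron transfer to the unsaturated thioester instead of the aldehyde;
- over-reduction of the γ-oxygenated product;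
- plain reduction or pinacol dimerisation of the aldehyde.

The fallback sets out from 4 and comes back at 9. It forms the same C2–C3 bond through a vinylchromium species. Gold-catalysed oxidation of the terminal alkyne (Ph3PAuNTf2, 8-methylquinoline N-oxide) in the presence of benzoic acid would give the α-benzoyloxy ketone F1. Stork–Zhao iodomethylenation ([Ph3PCH2I]I, NaN(SiMe3)2, THF, −78 °C) would give the Z iodoalkene F2, with iodine cis to C6. Selective Swern oxidation of the primary silyl ether would give the iodo aldehyde F3. An intramolecular Nozaki–Hiyama–Kishi reaction (CrCl2, cat. NiCl2, DMSO, high dilution) would then close the ring to 9.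

Step 10. The orthoester may open towards O4, or the acyl group may migrate between O4 and O5, which would erode the regioselectivity. The fallback sets out from 10 and comes back at 12. Butane-2,3-dione, HC(OMe)3 and catalytic camphorsulfonic acid in MeOH should tie up the trans-diequatorial O3/O4 pair as the butane-2,3-diacetal F9. Of the two hydroxyls left, O6–H is shielded by the C7 side chain, so one equivalent of BzCl should give the 5-benzoate F10. Aqueous CF3CO2H then frees O3 and O4 to give 12.

Step 4. Direct 1,2-addition of the disulfide may outrun CO insertion at the hindered internal carbon. The fallback sets out from 4 and comes back at 8. It builds the acceptor by carbonyl olefination instead of alkyne carbonylation.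
- NBS with catalytic AgNO3 would give the bromoalkyne F4.
- KMnO4 with NaHCO3 and MgSO4 in aqueous MeOH would give the α-keto ester F5.
- A Wittig reaction with Ph3P=CHSPh would give the methyl β-(phenylthio)acrylate F6 as an alkene mixture. The mixture is harmless because the ring closure does not depend on geometry.
- Selective Swern oxidation would give the ester aldehyde F7.
- SmI2 would give the methyl cyclohexenecarboxylate F8.
- i-Bu2AlH would then give 8.

Further compounds
F1 | step 6 | α-benzoyloxy ketone | O=C(c1ccccc1)OCC(=O)[C@H](O[Si](CC)(CC)CC)[C@H]1OC(C)(C)O[C@H]1CO[Si](CC)(CC)CC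
F2 | step 6 | Z iodoalkene | O=C(c1ccccc1)OC/C(=C/I)[C@H](O[Si](CC)(CC)CC)[C@H]1OC(C)(C)O[C@H]1CO[Si](CC)(CC)CC
F3 | step 6 | iodo aldehyde | O=C(c1ccccc1)OC/C(=C/I)[C@H](O[Si](CC)(CC)CC)[C@H]1OC(C)(C)O[C@H]1C=O
F4 | step 4 | bromoalkyne | BrC#C[C@H](O[Si](CC)(CC)CC)[C@H]1OC(C)(C)O[C@H]1CO[Si](CC)(CC)CC
F5 | step 4 | α-keto ester | COC(=O)C(=O)[C@H](O[Si](CC)(CC)CC)[C@H]1OC(C)(C)O[C@H]1CO[Si](CC)(CC)CC
F6 | step 4 | methyl β-(phenylthio)acrylate | COC(=O)C(=CSc1ccccc1)[C@H](O[Si](CC)(CC)CC)[C@H]1OC(C)(C)O[C@H]1CO[Si](CC)(CC)CC
F7 | step 4 | ester aldehyde | COC(=O)C(=CSc1ccccc1)[C@H](O[Si](CC)(CC)CC)[C@H]1OC(C)(C)O[C@H]1C=O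
F8 | step 4 | methyl cyclohexenecarboxylate | COC(=O)C1=C[C@@H](O)[C@@H]2OC(C)(C)O[C@@H]2[C@H]1O[Si](CC)(CC)CC
F9 | step 10 | butane-2,3-diacetal | O=C(OCC1=C[C@H]2OC(C)(OC)C(C)(OC)O[C@@H]2[C@H](O)[C@H]1O)c1ccccc1
F10 | step 10 | 5-benzoate | O=C(OCC1=C[C@H]2OC(C)(OC)C(C)(OC)O[C@@H]2[C@H](OC(=O)c2ccccc2)[C@H]1O)c1ccccc1
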